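The target is a C2-symmetric bis-chroman: two identical 8-acyl-5,7-dihydroxy-2,2-dimethylchroman units joined through C6 by one 6-methylheptylidene carbon. That carbon is cut first (aldehyde plus two monomers); the monomer is then cut at the C4–C4a bond of its pyran ring. The key step closes this ring by a gold(I)-catalysed 6-endo-dig hydroarylation of an aryl 1,1-dimethylpropargyl ether: arene carbon C4a, the only free position ortho to the ether oxygen (the other ortho carbon, C8, carries the acyl group), attacks the terminal alkyne carbon, which becomes C4. The precursor is the bis-benzyl-protected acylphloroglucinol carrying the propargyl ether on the phenol oxygen next to the ketone.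

Key step: step 4

Assumption (remark on the chemistry): (R)-2-methylbutanoic acid and 6-methylheptanal are taken as catalogue compounds. Both stereocentres of the target are (R); the bridging CH carries two identical aryl groups and is not a stereocentre.

Step 1
Reactants: 1 (R)-2-methylbutanoic acid; 2 phloroglucinol (benzene-1,3,5-triol)
Product: 4 (R)-2-methyl-1-(2,4,6-trihydroxyphenyl)butan-1-one, via (R)-2-methylbutanoyl chloride 3 (not isolated)
Conditions: (COCl)2, DMF (cat.), CH2Cl2, 0 °C → rt; then 2, AlCl3 (3.5 equiv), PhNO2/CH2Cl2, 0 °C → rt; aq. HCl work-up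
Reagents that add atoms: none
Why: Vilsmeier-catalysed acid chloride formation under neutral conditions followed by Friedel–Crafts C-acylation of the very nucleophilic phloroglucinol should stop at mono-acylation because the first acyl group deactivates the ring; the (R) centre is not formed here but carried over from 1, and low temperature with short contact time is chosen to keep it.

Step 2
Reactants: 4 (R)-2-methyl-1-(2,4,6-trihydroxyphenyl)butan-1-one
Product: 5 (R)-1-[2,4-bis(benzyloxy)-6-hydroxyphenyl]-2-methylbutan-1-one
Conditions: BnBr (2.1 equiv), K2CO3 (2.2 equiv), DMF, rt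
Reagents that add atoms: benzyl bromide, BrCc1ccccc1
Why: Williamson etherification should take the para phenol and one ortho phenol and then stop, because the last hydroxyl is held in a strong hydrogen bond to the ketone.

Step 3
Reactants: 5 (R)-1-[2,4-bis(benzyloxy)-6-hydroxyphenyl]-2-methylbutan-1-one
Product: 6 (R)-1-[2,4-bis(benzyloxy)-6-(2-methylbut-3-yn-2-yloxy)phenyl]-2-methylbutan-1-one
Conditions: 3-chloro-3-methylbut-1-yne (1.5 equiv), DBU (1.6 equiv), CuCl2·2H2O (1 mol%), MeCN, 0 °C → rt
Reagents that add atoms: 3-chloro-3-methylbut-1-yne, CC(C)(Cl)C#C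
Why: Copper-catalysed propargylic etherification proceeds through a copper acetylide/allenylidene that the phenoxide captures at the tertiary carbon, a pathway that tolerates hindered and hydrogen-bonded phenols where direct SN2 cannot operate.

Step 4
Reactants: 6 (R)-1-[2,4-bis(benzyloxy)-6-(2-methylbut-3-yn-2-yloxy)phenyl]-2-methylbutan-1-one
Product: 7 (R)-1-[5,7-bis(benzyloxy)-2,2-dimethyl-2H-chromen-8-yl]-2-methylbutan-1-one
Conditions: Ph3PAuNTf2 (2 mol%), CH2Cl2, rt
Reagents that add atoms: none
Why: The cationic gold(I) centre binds the terminal alkyne of 6 and the arene carbon ortho to the ether oxygen attacks the terminal alkyne carbon anti to gold, after which the Wheland intermediate rearomatises and the vinylgold species is protodeaurated to the 2H-chromene 7. The closest known reaction type is the gold(I)-catalysed intramolecular hydroarylation (Friedel–Crafts-type alkenylation) of aryl propargyl ethers to 2H-chromenes. The pyran ring closes in the 6-endo-dig mode. No stereocentre is formed, and the (R) centre next to the ketone is not at risk under neutral conditions at room temperature. The step needs regioselectivity between the two carbons ortho to the ether oxygen and 6-endo over 5-exo closure: the first is secured because the other ortho carbon carries the acyl group while the attacked carbon is activated ortho/para by all three oxygens, the second by the strain of the alternative 3-methylene-2,3-dihydrobenzofuran and by the electron-withdrawing propargylic oxygen, which disfavours positive charge at the internal alkyne carbon. Because the O–C(CH3)2 bond is never broken and both other phenols are benzylated, the ring oxygen stays on the carbon next to the acyl group.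

Step 5
Reactants: 7 (R)-1-[5,7-bis(benzyloxy)-2,2-dimethyl-2H-chromen-8-yl]-2-methylbutan-1-one
Product: 8 (R)-1-(5,7-dihydroxy-2,2-dimethylchroman-8-yl)-2-methylbutan-1-one
Conditions: H2 (1 atm), 10% Pd/C, EtOAc/MeOH, rt
Reagents that add atoms: none
Why: Heterogeneous hydrogenation should saturate the cis-styrenyl C3=C4 bond and cleave both benzyl ethers by hydrogenolysis in one operation, while the hindered, hydrogen-bonded aryl ketone and its α-stereocentre are left alone.

Step 6
Reactants: 8 (R)-1-(5,7-dihydroxy-2,2-dimethylchroman-8-yl)-2-methylbutan-1-one (2 equivalents); 9 6-methylheptanal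
Product: 11 6,6'-(6-methylheptane-1,1-diyl)bis{5,7-dihydroxy-2,2-dimethyl-8-[(2R)-2-methylbutanoyl]chroman} (the target), via ortho-quinone methide 10 (not isolated)
Conditions: 9 (0.5 equiv relative to 8), p-TsOH·H2O (10 mol%), CH2Cl2, rt
Reagents that add atoms: none
Why: Acid-catalysed Baeyer-type condensation: Friedel–Crafts hydroxyalkylation of C6 of 8 (its only free ring carbon, flanked by two hydroxyls) by the aldehyde and loss of water give the ortho-quinone methide 10, which is trapped by C6 of a second molecule of 8 in a Michael-type arylation; the new bridging carbon bears two identical aryl groups and is therefore not a stereocentre, and the two (R) centres come unchanged from 8.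

Compound list
1 | (R)-2-methylbutanoic acid | CC[C@@H](C)C(=O)O | starting material
2 | phloroglucinol (benzene-1,3,5-triol) | Oc1cc(O)cc(O)c1 | starting material
3 | (R)-2-methylbutanoyl chloride | CC[C@@H](C)C(=O)Cl | intermediate (not isolated)
4 | (R)-2-methyl-1-(2,4,6-trihydroxyphenyl)butan-1-one | CC[C@@H](C)C(=O)c1c(O)cc(O)cc1O | intermediate
5 | (R)-1-[2,4-bis(benzyloxy)-6-hydroxyphenyl]-2-methylbutan-1-one | CC[C@@H](C)C(=O)c1c(O)cc(OCc2ccccc2)cc1OCc1ccccc1 | intermediate
6 | (R)-1-[2,4-bis(benzyloxy)-6-(2-methylbut-3-yn-2-yloxy)phenyl]-2-methylbutan-1-one | CC[C@@H](C)C(=O)c1c(OC(C)(C)C#C)cc(OCc2ccccc2)cc1OCc1ccccc1 | intermediate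
7 | (R)-1-[5,7-bis(benzyloxy)-2,2-dimethyl-2H-chromen-8-yl]-2-methylbutan-1-one | CC[C@@H](C)C(=O)c1c(OCc2ccccc2)cc(OCc2ccccc2)c2c1OC(C)(C)C=C2 | intermediate
8 | (R)-1-(5,7-dihydroxy-2,2-dimethylchroman-8-yl)-2-methylbutan-1-one | CC[C@@H](C)C(=O)c1c(O)cc(O)c2c1OC(C)(C)CC2 | intermediate
9 | 6-methylheptanal | CC(C)CCCCC=O | starting material
10 | ortho-quinone methide: 7-hydroxy-2,2-dimethyl-6-(6-methylheptylidene)-8-[(2R)-2-methylbutanoyl]-3,4-dihydro-2H-chromen-5(6H)-one | CC[C@@H](C)C(=O)C1=C(O)C(=CCCCCC(C)C)C(=O)C2=C1OC(C)(C)CC2 | intermediate (not isolated)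
11 | 6,6'-(6-methylheptane-1,1-diyl)bis{5,7-dihydroxy-2,2-dimethyl-8-[(2R)-2-methylbutanoyl]chroman} | CC[C@@H](C)C(=O)c1c(O)c(C(CCCCC(C)C)c2c(O)c3c(c(C(=O)[C@H](C)CC)c2O)OC(C)(C)CC3)c(O)c2c1OC(C)(C)CC2 | target

Total step count: 6
Longest linear sequence: 6 steps (1 → 4 → 5 → 6 → 7 → 8 → 11)

Steps most likely to fail

Step 4 (key step). The gold centre may ionise the tertiary propargylic C–O bond, so that the tether is lost from the phenol, or the closure may run 5-exo instead of 6-endo. The fallback sets out from 6 and comes back to the route at 8, and it makes the same C–C bond by a sigmatropic shift instead of a metal-catalysed arylation. Semi-hydrogenation of the alkyne (H2, Lindlar catalyst, quinoline, EtOAc) should give the 1,1-dimethylallyl ether (R)-1-[2,4-bis(benzyloxy)-6-(2-methylbut-3-en-2-yloxy)phenyl]-2-methylbutan-1-one F1. An aromatic Claisen rearrangement (toluene, 110 °C) should move the allyl unit to the only free ortho carbon and give the ortho-prenylphenol (R)-1-[4,6-bis(benzyloxy)-2-hydroxy-3-(3-methylbut-2-en-1-yl)phenyl]-2-methylbutan-1-one F2. Acid-catalysed hydroalkoxylation (p-TsOH, CH2Cl2, rt) should close the pyran onto the only free phenol to give (R)-1-[5,7-bis(benzyloxy)-2,2-dimethylchroman-8-yl]-2-methylbutan-1-one F3. Hydrogenolysis under the conditions of step 5 then gives 8.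

Step 3. O-Alkylation of the hydrogen-bonded, doubly ortho-flanked phenol may be so slow that elimination of the tertiary chloride to the enyne takes over. The fallback sets out from 4 and comes back at 8, and it changes the protecting-group logic so that the ether is made on the first of two equivalent ortho phenols instead of on the last, chelated one. Mono-benzylation of the most acidic para phenol (BnBr 1.0 equiv, K2CO3, acetone, rt) should give (R)-1-[4-(benzyloxy)-2,6-dihydroxyphenyl]-2-methylbutan-1-one F4. Copper-catalysed propargylation as in step 3 should give the mono-ether (R)-1-[4-(benzyloxy)-2-hydroxy-6-(2-methylbut-3-yn-2-yloxy)phenyl]-2-methylbutan-1-one F5. Gold-catalysed cyclisation as in step 4 should give (R)-1-[5-(benzyloxy)-7-hydroxy-2,2-dimethyl-2H-chromen-8-yl]-2-methylbutan-1-one F6, whose ring oxygen is again fixed because the ether bond is not broken. Hydrogenation as in step 5 gives 8.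

Step 1. The enantiomeric purity may erode through enolisation or ketene formation in the acyl chloride–AlCl3 complex. The fallback sets out from 1 and comes back at 5, and it replaces the Friedel–Crafts acylation by acylation of an aryllithium. Acid 1 is coupled with N,O-dimethylhydroxylamine hydrochloride (EDC·HCl, N-methylmorpholine, CH2Cl2) to the Weinreb amide (R)-N-methoxy-N,2-dimethylbutanamide F7. Purchased 1,3,5-tris(benzyloxy)benzene F8 is brominated (NBS, CH2Cl2, 0 °C) to 2-bromo-1,3,5-tris(benzyloxy)benzene F9. Bromine–lithium exchange (n-BuLi, THF, −78 °C) should give 2,4,6-tris(benzyloxy)phenyllithium F10, and addition of F7 the ketone (R)-1-[2,4,6-tris(benzyloxy)phenyl]-2-methylbutan-1-one F11, the chelated tetrahedral intermediate protecting the α-stereocentre. Chelation-directed cleavage of one benzyl ether ortho to the carbonyl (BCl3 1.0 equiv, CH2Cl2, −78 °C) then gives 5.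

Further compounds
F1 | step 4 | (R)-1-[2,4-bis(benzyloxy)-6-(2-methylbut-3-en-2-yloxy)phenyl]-2-methylbutan-1-one | CC[C@@H](C)C(=O)c1c(OC(C)(C)C=C)cc(OCc2ccccc2)cc1OCc1ccccc1
F2 | step 4 | (R)-1-[4,6-bis(benzyloxy)-2-hydroxy-3-(3-methylbut-2-en-1-yl)phenyl]-2-methylbutan-1-one | CC[C@@H](C)C(=O)c1c(O)c(CC=C(C)C)c(OCc2ccccc2)cc1OCc1ccccc1
F3 | step 4 | (R)-1-[5,7-bis(benzyloxy)-2,2-dimethylchroman-8-yl]-2-methylbutan-1-one | CC[C@@H](C)C(=O)c1c(OCc2ccccc2)cc(OCc2ccccc2)c2c1OC(C)(C)CC2
F4 | step 3 | (R)-1-[4-(benzyloxy)-2,6-dihydroxyphenyl]-2-methylbutan-1-one | CC[C@@H](C)C(=O)c1c(O)cc(OCc2ccccc2)cc1O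
F5 | step 3 | (R)-1-[4-(benzyloxy)-2-hydroxy-6-(2-methylbut-3-yn-2-yloxy)phenyl]-2-methylbutan-1-one | CC[C@@H](C)C(=O)c1c(O)cc(OCc2ccccc2)cc1OC(C)(C)C#C
F6 | step 3 | (R)-1-[5-(benzyloxy)-7-hydroxy-2,2-dimethyl-2H-chromen-8-yl]-2-methylbutan-1-one | CC[C@@H](C)C(=O)c1c(O)cc(OCc2ccccc2)c2c1OC(C)(C)C=C2
F7 | step 1 | (R)-N-methoxy-N,2-dimethylbutanamide | CC[C@@H](C)C(=O)N(C)OC
F8 | step 1 | 1,3,5-tris(benzyloxy)benzene (purchased) | c1ccc(COc2cc(OCc3ccccc3)cc(OCc3ccccc3)c2)cc1
F9 | step 1 | 2-bromo-1,3,5-tris(benzyloxy)benzene | Brc1c(OCc2ccccc2)cc(OCc2ccccc2)cc1OCc1ccccc1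
F10 | step 1 | 2,4,6-tris(benzyloxy)phenyllithium | [Li]c1c(OCc2ccccc2)cc(OCc2ccccc2)cc1OCc1ccccc1
F11 | step 1 | (R)-1-[2,4,6-tris(benzyloxy)phenyl]-2-methylbutan-1-one | CC[C@@H](C)C(=O)c1c(OCc2ccccc2)cc(OCc2ccccc2)cc1OCc1ccccc1
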